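**Strategy.** The route rests on cleaving the cyclobutane bond C4–C10 (longipinane numbering). C10 is a methyl-bearing quaternary carbon next to the C9 carbinol, the mark of a reductively opened 9,10-epoxide, and it lies 1,3 to C4 across the cyclohexenone ring. The precursor is therefore a cis-fused 4,10-secolongipinane (a himachalane) carrying the 9,10-epoxide, both esters and a 3-en-2-one. Cp2TiCl opens the epoxide to the C10 radical, which closes the four-membered ring onto C4 (4-exo-trig) and so makes the tricycle, the quaternary centre and the free 9-OH in one operation. A 1,2-carbonyl transposition then finishes the enone. The bicycle comes from (1S,4R)-p-mentha-2,8-dien-1-ol by Ireland–Claisen rearrangement, alkoxyallylboration and ring-closing metathesis.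

Key step: step 12

**Remarks on the chemistry.**
- Numbering: longipinane numbering is used for the target and for all bicyclic and tricyclic intermediates. C1 is the ketone carbon, C2=C3 the enone alkene (methyl on C3), C4, C5, C11 and C10 the cyclobutane carbons, C6 the gem-dimethyl carbon, C7 (angelate), C8 (isovalerate) and C9 (OH) the oxygenated carbons, and C10 the quaternary carbon with the methyl group. The bicyclic intermediates lack only the C4–C10 bond and are named as 4,10-secolongipinanes.
- Assumption: (1S,4R)-p-mentha-2,8-dien-1-ol (hydroxyl cis to isopropenyl), allyl methoxymethyl ether and (+)-Ipc2BOMe (from (−)-α-pinene) are taken as commercial.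
- The configuration at C3 of ketone 24 is not controlled and is erased in step 13.

**Route**

Step 1
Reactants: 1 (1S,4R)-p-mentha-2,8-dien-1-ol; 2 isobutyryl chloride
Product: 3 (1S,4R)-1-methyl-4-(prop-1-en-2-yl)cyclohex-2-en-1-yl 2-methylpropanoate
Conditions: Et3N, DMAP (cat.), CH2Cl2, 0 °C to rt
Reagents that add atoms: isobutyryl chloride, CC(C)C(=O)Cl
Why: DMAP-catalysed acylation of the tertiary allylic alcohol under basic conditions avoids ionisation of the allylic C–O bond and touches no stereocentre.

Step 2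
Reactants: 3 (1S,4R)-1-methyl-4-(prop-1-en-2-yl)cyclohex-2-en-1-yl 2-methylpropanoate
Product: 7 2-methyl-2-[(1S,6R)-3-methyl-6-(prop-1-en-2-yl)cyclohex-2-en-1-yl]propanoic acid, via lithium ester enolate 4 (not isolated), via trimethylsilyl ketene acetal 5 (not isolated), via trimethylsilyl ester 6 (not isolated)
Conditions: LiN(iPr)2, THF, −78 °C; Me3SiCl, Et3N, −78 °C to 60 °C; then 1 M HCl
Reagents that add atoms: none
Why: Ireland–Claisen rearrangement delivers the CMe2 carbon suprafacially to the ring carbon on the face that carried the oxygen, which is cis to the isopropenyl group, so the new stereocentre (later C5) is set by 1,3-chirality transfer, the alkene moves to its later 3,4-position, and the symmetric ketene acetal raises no E/Z question.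

Step 3
Reactants: 7 2-methyl-2-[(1S,6R)-3-methyl-6-(prop-1-en-2-yl)cyclohex-2-en-1-yl]propanoic acid
Product: 8 2-methyl-2-[(1S,6R)-3-methyl-6-(prop-1-en-2-yl)cyclohex-2-en-1-yl]propan-1-ol
Conditions: LiAlH4, Et2O, 0 °C to reflux; aqueous NaOH work-up
Reagents that add atoms: none
Why: Hydride reduction of the carboxylic acid leaves the two isolated alkenes and both stereocentres untouched.

Step 4
Reactants: 8 2-methyl-2-[(1S,6R)-3-methyl-6-(prop-1-en-2-yl)cyclohex-2-en-1-yl]propan-1-ol
Product: 9 2-methyl-2-[(1S,6R)-3-methyl-6-(prop-1-en-2-yl)cyclohex-2-en-1-yl]propanal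
Conditions: Dess–Martin periodinane, NaHCO3, CH2Cl2, rt
Reagents that add atoms: none
Why: Dess–Martin oxidation stops at the aldehyde, which has no α-hydrogen and therefore cannot epimerise or enolise.

Step 5
Reactants: 9 2-methyl-2-[(1S,6R)-3-methyl-6-(prop-1-en-2-yl)cyclohex-2-en-1-yl]propanal; 10 allyl methoxymethyl ether
Product: 13 (3S,4S)-4-(methoxymethoxy)-2-methyl-2-[(1S,6R)-3-methyl-6-(prop-1-en-2-yl)cyclohex-2-en-1-yl]hex-5-en-3-ol, via (Z)-alkoxyallyl diisopinocampheylborane 11 (not isolated), via borinate adduct 12 (not isolated)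
Conditions: 10, s-BuLi, THF, −78 °C; (+)-Ipc2BOMe; BF3·OEt2; then 9, −78 °C; NaOH, H2O2, rt
Reagents that add atoms: allyl methoxymethyl ether, C=CCOCOC
Why: Brown (Z)-γ-alkoxyallylboration through a chair Zimmerman–Traxler transition state gives the syn 1,2-diol monoether (later C7 and C8, trans on the ring), and the isopinocampheyl groups from (−)-α-pinene direct attack to the Re face of the aldehyde, giving the (3S,4S) isomer under reagent control.

Step 6
Reactants: 13 (3S,4S)-4-(methoxymethoxy)-2-methyl-2-[(1S,6R)-3-methyl-6-(prop-1-en-2-yl)cyclohex-2-en-1-yl]hex-5-en-3-ol; 14 angelic acid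
Product: 15 (3S,4S)-4-(methoxymethoxy)-2-methyl-2-[(1S,6R)-3-methyl-6-(prop-1-en-2-yl)cyclohex-2-en-1-yl]hex-5-en-3-yl (Z)-2-methylbut-2-enoate
Conditions: 14, 2,4,6-trichlorobenzoyl chloride, Et3N, toluene, rt; then 13, 80 °C
Reagents that add atoms: angelic acid, C/C=C(/C)C(=O)O
Why: Yamaguchi-type acylation with the preformed mixed anhydride and no nucleophilic catalyst esterifies the hindered alcohol without Z to E isomerisation of the angelate.

Step 7
Reactants: 15 (3S,4S)-4-(methoxymethoxy)-2-methyl-2-[(1S,6R)-3-methyl-6-(prop-1-en-2-yl)cyclohex-2-en-1-yl]hex-5-en-3-yl (Z)-2-methylbut-2-enoate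
Product: 16 7-angeloyloxy-8-(methoxymethoxy)-4,10-secolongipina-3,9-diene (cis ring fusion, 7-O trans to 8-O)
Conditions: second-generation Grubbs catalyst (5 mol %), CH2Cl2, 40 °C
Reagents that add atoms: none
Why: Ring-closing metathesis of the vinyl and isopropenyl groups, held cis on the cyclohexene and helped by the gem-dimethyl group, forms the seven-membered ring with its trisubstituted 9,10-alkene, while the ring alkene and the angelate are inert.

Step 8
Reactants: 16 7-angeloyloxy-8-(methoxymethoxy)-4,10-secolongipina-3,9-diene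
Product: 17 7-angeloyloxy-4,10-secolongipina-3,9-dien-8-ol
Conditions: ZnBr2, n-PrSH, CH2Cl2, 0 °C
Reagents that add atoms: none
Why: Lewis acid-assisted thiolysis of the acetal removes the methoxymethyl group within minutes under conditions too mild to ionise the allylic C8–O bond or to isomerise the angelate.

Step 9
Reactants: 17 7-angeloyloxy-4,10-secolongipina-3,9-dien-8-ol
Product: 18 7-angeloyloxy-9,10-epoxy-4,10-secolongipin-3-en-8-ol (epoxide cis to 8-OH)
Conditions: VO(acac)2 (cat.), t-BuOOH, CH2Cl2, 0 °C to rt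
Reagents that add atoms: tert-butyl hydroperoxide, CC(C)(C)OO
Why: Vanadium-catalysed hydroxyl-directed epoxidation reacts only at the allylic-alcohol alkene and delivers oxygen syn to the 8-hydroxyl, which sets C9 with the 8,9-cis relationship of the target.

Step 10
Reactants: 18 7-angeloyloxy-9,10-epoxy-4,10-secolongipin-3-en-8-ol; 19 isovaleryl chloride
Product: 20 7-angeloyloxy-9,10-epoxy-8-isovaleryloxy-4,10-secolongipin-3-ene
Conditions: pyridine, DMAP (cat.), CH2Cl2, 0 °C
Reagents that add atoms: isovaleryl chloride, CC(C)CC(=O)Cl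
Why: Acylation of the only free hydroxyl places the isovalerate on O8 while the future 9-OH is still masked in the epoxide, so the three oxygens are differentiated without protecting groups.

Step 11
Reactants: 20 7-angeloyloxy-9,10-epoxy-8-isovaleryloxy-4,10-secolongipin-3-ene
Product: 21 7-angeloyloxy-9,10-epoxy-8-isovaleryloxy-4,10-secolongipin-3-en-2-one
Conditions: Rh2(cap)4 (cap = caprolactamate, 1 mol %), t-BuOOH (aq.), K2CO3, CH2Cl2, rt
Reagents that add atoms: tert-butyl hydroperoxide, CC(C)(C)OO
Why: Peroxyl-radical allylic oxidation converts C2, the only allylic methylene of the one remaining electron-rich alkene, into the ketone (the other allylic site, C5–H, is tertiary and shielded by the quaternary C6), giving the carvone-type enone that serves as radical acceptor.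

Step 12
Reactants: 21 7-angeloyloxy-9,10-epoxy-8-isovaleryloxy-4,10-secolongipin-3-en-2-one
Product: 24 7-angeloyloxy-9-hydroxy-8-isovaleryloxylongipinan-2-one (C3 epimers), via 9-titanoxy C10 radical 22 (not isolated), via titanium enolate 23 (not isolated)
Conditions: Cp2TiCl2, Zn dust, THF, rt (21 added slowly to the green Cp2TiCl solution, 0.01 M); then aq. NaH2PO4
Reagents that add atoms: none
Why: Cp2TiCl transfers one electron to the epoxide, which opens at the more substituted C10–O bond to the tertiary C10 radical with O9 held as a titanium alkoxide (22); this nucleophilic radical adds to C4, the β-carbon of the 3-en-2-one, and the α-keto radical is reduced by a second Cp2TiCl to the titanium enolate 23, which is protonated on work-up. The closest known reaction type is the titanocene-mediated reductive epoxide opening with radical cyclisation, whose 4-exo variant converts carvone-derived 8,9-epoxy enones into pinanes, that is, the same bond in the same bicyclo[3.1.1]heptane. The cyclobutane closes 4-exo-trig, and with it the second seven-membered ring of the tricycle. C10 is set by the existing seven-membered ring, which ties C9 to C6 on the face away from the enone bridge so that the methyl group must end up over that bridge, and C4 is set by the cis ring fusion, because the radical centre held on C11 can reach only the C4 face syn to the C11–C10 bond; C3 is not controlled and is erased later. The step needs ring closure to outrun reduction or β-hydride loss of the tertiary radical and needs 1,4- over 1,2-attack on the enone: the quaternary C6 keeps the C5–C6 bond equatorial and hence the C11–C10 bond axial over C4, the radical and acceptor polarities are matched, and reduction of the α-keto radical makes the closure irreversible.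

Step 13
Reactants: 24 7-angeloyloxy-9-hydroxy-8-isovaleryloxylongipinan-2-one
Product: 25 7-angeloyloxy-2,9-dihydroxy-8-isovaleryloxylongipin-2-en-1-one
Conditions: SeO2, dioxane/H2O, 90 °C
Reagents that add atoms: selenium dioxide, O=[Se]=O
Why: Riley oxidation of the only α-methylene (C1) gives the 1,2-dione, which can enolise only toward C3 because C11 and C4 are bridgeheads, so the diosphenol carries the carbonyl on C1 and the alkene at C2=C3.

Step 14
Reactants: 25 7-angeloyloxy-2,9-dihydroxy-8-isovaleryloxylongipin-2-en-1-one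
Product: 26 7-angeloyloxy-9-hydroxy-8-isovaleryloxy-2-(trifluoromethanesulfonyloxy)longipin-2-en-1-one
Conditions: PhNTf2, Et3N, DMAP (cat.), CH2Cl2, 0 °C to rt
Reagents that add atoms: N-phenylbis(trifluoromethanesulfonimide), O=S(=O)(N(c1ccccc1)S(=O)(=O)C(F)(F)F)C(F)(F)F
Why: The mild triflating agent sulfonylates the acidic enol hydroxyl and not the hindered secondary 9-OH.

Step 15
Reactants: 26 7-angeloyloxy-9-hydroxy-8-isovaleryloxy-2-(trifluoromethanesulfonyloxy)longipin-2-en-1-one
Product: 27 (4R,5S,7S,8S,9S,10R,11R)-7-angeloyloxy-9-hydroxy-8-(3-methylbutanoyloxy)longipin-2-en-1-one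
Conditions: Pd(OAc)2 (cat.), PPh3, HCO2H, Et3N, DMF, 60 °C
Reagents that add atoms: none
Why: Palladium-catalysed formate reduction of the α-keto enol triflate replaces the triflate by hydrogen and leaves the enone, the esters and the free hydroxyl untouched, which completes the 1,2-carbonyl transposition.

**Compound list**

1 | (1S,4R)-p-mentha-2,8-dien-1-ol (hydroxyl cis to isopropenyl) | C[C@@]1(O)C=C[C@H](C(C)=C)CC1 | starting material
2 | isobutyryl chloride | CC(C)C(=O)Cl | starting material
3 | (1S,4R)-1-methyl-4-(prop-1-en-2-yl)cyclohex-2-en-1-yl 2-methylpropanoate | CC(C)C(=O)O[C@]1(C)C=C[C@H](C(C)=C)CC1 | intermediate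
4 | lithium enolate of ester 3 | CC(C)=C(O[Li])O[C@]1(C)C=C[C@H](C(C)=C)CC1 | intermediate
5 | trimethylsilyl ketene acetal of ester 3 | CC(C)=C(O[Si](C)(C)C)O[C@]1(C)C=C[C@H](C(C)=C)CC1 | intermediate
6 | trimethylsilyl ester of acid 7 | CC1=C[C@H](C(C)(C)C(=O)O[Si](C)(C)C)[C@H](C(C)=C)CC1 | intermediate
7 | 2-methyl-2-[(1S,6R)-3-methyl-6-(prop-1-en-2-yl)cyclohex-2-en-1-yl]propanoic acid | CC1=C[C@H](C(C)(C)C(=O)O)[C@H](C(C)=C)CC1 | intermediate
8 | 2-methyl-2-[(1S,6R)-3-methyl-6-(prop-1-en-2-yl)cyclohex-2-en-1-yl]propan-1-ol | CC1=C[C@H](C(C)(C)CO)[C@H](C(C)=C)CC1 | intermediate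
9 | 2-methyl-2-[(1S,6R)-3-methyl-6-(prop-1-en-2-yl)cyclohex-2-en-1-yl]propanal | CC1=C[C@H](C(C)(C)C=O)[C@H](C(C)=C)CC1 | intermediate
10 | allyl methoxymethyl ether | C=CCOCOC | starting material
11 | [(Z)-3-(methoxymethoxy)allyl]diisopinocampheylborane (isopinocampheyl groups from (−)-α-pinene) | COCO/C=C\CB([C@H]1C[C@H]2C[C@@H]([C@@H]1C)C2(C)C)[C@H]1C[C@H]2C[C@@H]([C@@H]1C)C2(C)C | intermediate
12 | diisopinocampheylborinate of alcohol 13 | CC1=C[C@H](C(C)(C)[C@H](OB([C@H]2C[C@H]3C[C@@H]([C@@H]2C)C3(C)C)[C@H]2C[C@H]3C[C@@H]([C@@H]2C)C3(C)C)[C@@H](OCOC)C=C)[C@H](C(C)=C)CC1 | intermediate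
13 | (3S,4S)-4-(methoxymethoxy)-2-methyl-2-[(1S,6R)-3-methyl-6-(prop-1-en-2-yl)cyclohex-2-en-1-yl]hex-5-en-3-ol | CC1=C[C@H](C(C)(C)[C@H](O)[C@@H](OCOC)C=C)[C@H](C(C)=C)CC1 | intermediate
14 | angelic acid, (Z)-2-methylbut-2-enoic acid | C/C=C(/C)C(=O)O | starting material
15 | angelate of alcohol 13 | C/C=C(/C)C(=O)O[C@H]([C@@H](OCOC)C=C)C(C)(C)[C@H]1C=C(C)CC[C@H]1C(C)=C | intermediate
16 | 7-angeloyloxy-8-(methoxymethoxy)-4,10-secolongipina-3,9-diene | C/C=C(/C)C(=O)O[C@@H]1[C@@H](OCOC)C=C(C)[C@@H]2CCC(C)=C[C@@H]2C1(C)C | intermediate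
17 | 7-angeloyloxy-4,10-secolongipina-3,9-dien-8-ol | C/C=C(/C)C(=O)O[C@@H]1[C@@H](O)C=C(C)[C@@H]2CCC(C)=C[C@@H]2C1(C)C | intermediate
18 | 7-angeloyloxy-9,10-epoxy-4,10-secolongipin-3-en-8-ol (epoxide cis to 8-OH) | C/C=C(/C)C(=O)O[C@@H]1[C@@H](O)[C@H]3O[C@@]3(C)[C@@H]2CCC(C)=C[C@@H]2C1(C)C | intermediate
19 | isovaleryl chloride, 3-methylbutanoyl chloride | CC(C)CC(=O)Cl | starting material
20 | 7-angeloyloxy-9,10-epoxy-8-isovaleryloxy-4,10-secolongipin-3-ene | C/C=C(/C)C(=O)O[C@@H]1[C@@H](OC(=O)CC(C)C)[C@H]3O[C@@]3(C)[C@@H]2CCC(C)=C[C@@H]2C1(C)C | intermediate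
21 | 7-angeloyloxy-9,10-epoxy-8-isovaleryloxy-4,10-secolongipin-3-en-2-one | C/C=C(/C)C(=O)O[C@@H]1[C@@H](OC(=O)CC(C)C)[C@H]3O[C@@]3(C)[C@@H]2CC(=O)C(C)=C[C@@H]2C1(C)C | intermediate
22 | C10 radical of 21 with O9 bound to Cp2TiCl | C/C=C(/C)C(=O)O[C@@H]1[C@@H](OC(=O)CC(C)C)[C@@H](O[Ti](Cl)(C4C=CC=C4)C4C=CC=C4)[C](C)[C@@H]2CC(=O)C(C)=C[C@@H]2C1(C)C | intermediate
23 | titanium enolate (O2) and titanium alkoxide (O9) of ketone 24 | C/C=C(/C)C(=O)O[C@@H]1[C@@H](OC(=O)CC(C)C)[C@@H](O[Ti](Cl)(C4C=CC=C4)C4C=CC=C4)[C@@]2(C)[C@@H]3CC(O[Ti](Cl)(C4C=CC=C4)C4C=CC=C4)=C(C)[C@H]2[C@@H]3C1(C)C | intermediate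
24 | 7-angeloyloxy-9-hydroxy-8-isovaleryloxylongipinan-2-one (C3 epimers) | C/C=C(/C)C(=O)O[C@@H]1[C@@H](OC(=O)CC(C)C)[C@@H](O)[C@@]2(C)[C@@H]3CC(=O)C(C)[C@H]2[C@@H]3C1(C)C | intermediate
25 | 7-angeloyloxy-2,9-dihydroxy-8-isovaleryloxylongipin-2-en-1-one | C/C=C(/C)C(=O)O[C@@H]1[C@@H](OC(=O)CC(C)C)[C@@H](O)[C@@]2(C)[C@@H]3C(=O)C(O)=C(C)[C@H]2[C@@H]3C1(C)C | intermediate
26 | 2-triflate of diosphenol 25 | C/C=C(/C)C(=O)O[C@@H]1[C@@H](OC(=O)CC(C)C)[C@@H](O)[C@@]2(C)[C@@H]3C(=O)C(OS(=O)(=O)C(F)(F)F)=C(C)[C@H]2[C@@H]3C1(C)C | intermediate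
27 | (4R,5S,7S,8S,9S,10R,11R)-7-angeloyloxy-9-hydroxy-8-(3-methylbutanoyloxy)longipin-2-en-1-one | C/C=C(/C)C(=O)O[C@@H]1[C@@H](OC(=O)CC(C)C)[C@@H](O)[C@@]2(C)[C@@H]3C(=O)C=C(C)[C@H]2[C@@H]3C1(C)C | target

**Summary**

Total step count: 15. Longest linear sequence: 15 steps (1 to 27).

**Steps most likely to fail**

Step 12. The tertiary C10 radical may be reduced, lose a β-hydrogen or abstract hydrogen from the solvent faster than it closes the strained four-membered ring, or it may add to the carbonyl carbon instead of the β-carbon. From 21, the same Cp2TiCl treatment run at normal concentration would be expected to give, by β-hydride loss from the titanium-trapped radical, the exo-methylene allylic alcohol F1. F1 would then be cyclised with Fe(acac)3 and PhSiH3 in EtOH at 60 °C: hydrogen-atom transfer to the methylene carbon regenerates the same C10 radical in a medium that contains no stoichiometric radical reductant, and Giese-type 4-exo closure onto C4 followed by reduction and protonation of the α-keto radical brings the route back at 24.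

Step 11. Hydrogen abstraction at the tertiary allylic C5–H, mixed-peroxide formation or loss of the epoxide may compete with clean oxidation of C2. From 20, SeO2 (cat.) with t-BuOOH in CH2Cl2 would hydroxylate the ring methylene next to the methyl-bearing alkene carbon by an ene and [2,3]-shift sequence to give the allylic alcohol F2, and Dess–Martin periodinane would oxidise F2 to 21.

Step 13. The hindered ketone may fail to react, the tertiary C3–H may be hydroxylated instead of C1, or the angelate may isomerise from Z to E at 90 °C. From 24, nitrosation of the only α-methylene with t-BuONO and HCl in THF at 0 °C would give the α-hydroxyimino ketone F3, and exchange of the oxime with aqueous glyoxylic acid at rt would release the 1,2-dione, which enolises to 25.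

**Further compounds**

F1 | step 12 | 7-angeloyloxy-9-hydroxy-8-isovaleryloxy-4,10-secolongipina-3,10(14)-dien-2-one | C/C=C(/C)C(=O)O[C@@H]1[C@@H](OC(=O)CC(C)C)[C@@H](O)C(=C)[C@@H]2CC(=O)C(C)=C[C@@H]2C1(C)C
F2 | step 11 | 7-angeloyloxy-9,10-epoxy-8-isovaleryloxy-4,10-secolongipin-3-en-2-ol | C/C=C(/C)C(=O)O[C@@H]1[C@@H](OC(=O)CC(C)C)[C@H]3O[C@@]3(C)[C@@H]2CC(O)C(C)=C[C@@H]2C1(C)C
F3 | step 13 | 7-angeloyloxy-9-hydroxy-1-(hydroxyimino)-8-isovaleryloxylongipinan-2-one | C/C=C(/C)C(=O)O[C@@H]1[C@@H](OC(=O)CC(C)C)[C@@H](O)[C@@]2(C)[C@@H]3C(=NO)C(=O)C(C)[C@H]2[C@@H]3C1(C)C
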